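**Plan**

1. Numbering follows the isochromene skeleton: C1 lactone carbonyl, O2, C3, C4, C4a, C5 (quaternary centre), C6 ketone, C7, C8 (enol carbon), C8a; C1' is the first farnesyl carbon.
2. Retrosynthetic cuts, in order: C6–C7 (carbocycle opened to a methyl ester on C5 and an ethyl ketone at C8), C5–C1' (farnesyl), C4a–C5 (propanoate arm), C8–C8a (propanoyl group); this leaves triacetic acid lactone.
3. Forward: the pyranone ring is bought, acylated at C8a, chlorinated at C4a, coupled with a propanoate zinc enolate and farnesylated at C5; the carbocycle is closed last by an intramolecular Claisen (Dieckmann) condensation.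
4. Enabling feature: C6 lies between the hydrogen-free C5 and C7, the only enolisable α-carbon of the C8 ketone. C5 and C8 sit on the adjacent pyranone carbons C4a and C8a, so enolate and ester are held together. The product is a vinylogous acid (C6=O, C8–OH, C1=O) whose deprotonation drives the closure, so one event creates the whole non-aromatic diketo-enol carbocycle from a monocyclic pyranone.
5. Stereochemistry: the single stereocentre C5 is set as (S) by catalytic asymmetric phase-transfer farnesylation and, being quaternary, cannot epimerise afterwards. The 2E,6E geometry is carried in from farnesyl bromide by SN2 displacement.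

Key step: step 5

Assumption: which antipode of the phase-transfer catalyst gives the (S) centre cannot be derived in advance for this new enolate; both antipodes are commercial, the one giving (S) is fixed in a first screen, and it is written below as the (S,S) catalyst.

**Step 1**
Reactants: 1 4-hydroxy-6-methyl-2H-pyran-2-one (triacetic acid lactone); 2 propanoic acid
Product: 4 4-hydroxy-6-methyl-3-propanoyl-2H-pyran-2-one, via O-propanoyl ester 3 (not isolated)
Conditions: DCC, DMAP, toluene, rt then 100 °C
Reagents that add atoms: none
Why: Steglich esterification of the 4-hydroxyl should give ester 3, and DMAP then moves the acyl group from oxygen to C3 (Fries-type O-to-C acyl migration), the standard route to 3-acyl-4-hydroxy-2-pyranones; no stereocentre is formed.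

**Step 2**
Reactants: 4 4-hydroxy-6-methyl-3-propanoyl-2H-pyran-2-one
Product: 5 4-chloro-6-methyl-3-propanoyl-2H-pyran-2-one
Conditions: (COCl)2, DMF (cat.), CH2Cl2, 0 °C to rt
Reagents that add atoms: oxalyl chloride, ClC(=O)C(=O)Cl
Why: DMF-catalysed conversion of a vinylogous acid into its vinylogous acid chloride, as practised on 2-acylcyclohexane-1,3-diones, should place chlorine on ring carbon C4 because the ring oxygen is the enol oxygen of the acylpyranone; no stereocentre is formed.

**Step 3**
Reactants: 5 4-chloro-6-methyl-3-propanoyl-2H-pyran-2-one; 6 methyl 2-bromopropanoate (racemic)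
Product: 8 methyl 2-(6-methyl-2-oxo-3-propanoyl-2H-pyran-4-yl)propanoate (racemic), via Reformatsky reagent 7 (not isolated)
Conditions: 6, Zn dust, TMSCl (cat.), THF, 40 °C (2.2 equiv of 7); then 5, Pd(dba)2 (3 mol%), P(t-Bu)3 (3 mol%), THF, rt; aq NH4Cl
Reagents that add atoms: none
Why: Negishi-type coupling of a Reformatsky reagent, in which zerovalent palladium inserts into the activated C4–Cl bond of the β-chloro enone and transmetalation with zinc enolate 7 and reductive elimination form the C–C bond; the mild zinc enolate should spare the ketone and the lactone, and the new stereocentre is left racemic on purpose because it is deprotonated in the next step.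

**Step 4**
Reactants: 8 methyl 2-(6-methyl-2-oxo-3-propanoyl-2H-pyran-4-yl)propanoate (racemic); 9 (2E,6E)-farnesyl bromide
Product: 10 methyl (2S,4E,8E)-2,5,9,13-tetramethyl-2-(6-methyl-2-oxo-3-propanoyl-2H-pyran-4-yl)tetradeca-4,8,12-trienoate
Conditions: (S,S)-3,4,5-trifluorophenyl-NAS bromide (C2-symmetric N-spiro binaphthyl ammonium bromide, 3 mol%), Cs2CO3 (solid), toluene, −20 °C
Reagents that add atoms: none
Why: Asymmetric phase-transfer alkylation, in which carbonate removes the one strongly acidic C–H (α to the ester and vinylogous to the ketone and the lactone carbonyl), the extended enolate is paired with the chiral ammonium ion that shields one face, and SN2 attack of carbon on the primary allylic bromide sets the quaternary (S) centre under catalyst control with the E,E geometry of the chain retained.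

**Step 5**
Reactants: 10 methyl (2S,4E,8E)-2,5,9,13-tetramethyl-2-(6-methyl-2-oxo-3-propanoyl-2H-pyran-4-yl)tetradeca-4,8,12-trienoate
Product: 11 (5S)-8-hydroxy-3,5,7-trimethyl-5-[(2E,6E)-3,7,11-trimethyldodeca-2,6,10-trien-1-yl]-1H-isochromene-1,6(5H)-dione (5-farnesyl-isochromene)
Conditions: LiN(SiMe3)2 (2.2 equiv), THF, −78 °C to 0 °C; then cold 1 M HCl
Reagents that add atoms: none
Why: LiN(SiMe3)2 removes a proton from C7, the only enolisable α-carbon of the C8 ketone (the other α-position is the fully substituted pyranone carbon C8a), and the lithium enolate adds to the methyl ester carbonyl C6 on the quaternary carbon C5; collapse of the tetrahedral adduct expels methoxide, and the released base deprotonates the new 1,3-dicarbonyl unit, which makes the condensation irreversible. The closest known reaction type is the Dieckmann (intramolecular Claisen) condensation of ortho-acylaryl acetic esters to 4,4-disubstituted naphthalene-1,3-diones and of δ-keto esters to cyclic 1,3-diones. The carbocycle closes in the 6-(enolendo)-exo-trig mode, since both enolate carbons C7 and C8 lie inside the new ring. No stereocentre is formed, and the (S) centre at C5 carries no hydrogen and lies outside every enolate, so it cannot be scrambled. The step needs C- over O-acylation and attack by the C7 enolate rather than by other anions: O-acylation is reversed by the released methoxide whereas C-acylation ends in the stabilised enolate, the anion at the ring methyl group cannot reach C6 without a meta bridge across the pyranone, and the adjacent ring positions C4a and C8a hold enolate and ester within bonding distance. Acidification should give the C8 enol hydrogen-bonded to the lactone carbonyl C1, the tautomer drawn for the target.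

**Compound list**

1 | 4-hydroxy-6-methyl-2H-pyran-2-one (triacetic acid lactone) | Cc1cc(O)cc(=O)o1 | starting material
2 | propanoic acid | CCC(=O)O | starting material
3 | 6-methyl-2-oxo-2H-pyran-4-yl propanoate | CCC(=O)Oc1cc(C)oc(=O)c1 | intermediate
4 | 4-hydroxy-6-methyl-3-propanoyl-2H-pyran-2-one | CCC(=O)c1c(O)cc(C)oc1=O | intermediate
5 | 4-chloro-6-methyl-3-propanoyl-2H-pyran-2-one | CCC(=O)c1c(Cl)cc(C)oc1=O | intermediate
6 | methyl 2-bromopropanoate (racemic) | COC(=O)C(C)Br | starting material
7 | (1-methoxy-1-oxopropan-2-yl)zinc bromide (Reformatsky reagent) | COC(=O)C(C)[Zn]Br | intermediate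
8 | methyl 2-(6-methyl-2-oxo-3-propanoyl-2H-pyran-4-yl)propanoate (racemic) | CCC(=O)c1c(C(C)C(=O)OC)cc(C)oc1=O | intermediate
9 | (2E,6E)-farnesyl bromide | CC(C)=CCC/C(C)=C/CC/C(C)=C/CBr | starting material
10 | methyl (2S,4E,8E)-2,5,9,13-tetramethyl-2-(6-methyl-2-oxo-3-propanoyl-2H-pyran-4-yl)tetradeca-4,8,12-trienoate | CC(C)=CCC/C(C)=C/CC/C(C)=C/C[C@](C)(C(=O)OC)c1c(C(=O)CC)c(=O)oc(C)c1 | intermediate
11 | (5S)-8-hydroxy-3,5,7-trimethyl-5-[(2E,6E)-3,7,11-trimethyldodeca-2,6,10-trien-1-yl]-1H-isochromene-1,6(5H)-dione | CC(C)=CCC/C(C)=C/CC/C(C)=C/C[C@]1(C)C(=O)C(C)=C(O)c2c1cc(C)oc2=O | target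

**Totals and risks**

Total step count: 5. Longest linear sequence: 5 steps (1 → 4 → 5 → 8 → 10 → 11).

Steps most likely to fail:

Step 4. The risk is poor enantiofacial discrimination, because the extended enolate of 8 is acyclic and can adopt two geometries about the C4a–C5 bond that expose opposite faces to the catalyst; O-alkylation of the delocalised anion may also compete. The fallback sets out from 8 and replaces catalyst control by resolution: farnesylation with 9 without a chiral catalyst (Cs2CO3, Bu4NBr (cat.), toluene, 0 °C) should give 10 together with an equal amount of its mirror image, methyl (2R,4E,8E)-2,5,9,13-tetramethyl-2-(6-methyl-2-oxo-3-propanoyl-2H-pyran-4-yl)tetradeca-4,8,12-trienoate F1. The two are separated by preparative chromatography on a chiral stationary phase (supercritical CO2/MeOH), and the (S)-ester comes back to the route as 10.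

Step 3. The risk is addition of the zinc enolate to the propanoyl carbonyl, or premature ring closure of the zinc dienolate of 8 onto its own ester with aromatisation before work-up. The fallback sets out from 5 and uses a metal-free addition–elimination followed by acidic decarboxylation, so that no enolate of 8 is ever present. The potassium salt of 2,2,5-trimethyl-1,3-dioxane-4,6-dione (K2CO3, MeCN, rt) should displace chloride to give 2,2,5-trimethyl-5-(6-methyl-2-oxo-3-propanoyl-2H-pyran-4-yl)-1,3-dioxane-4,6-dione F2. Heating in MeOH with HCl (cat.) opens the dioxanedione to the malonic half ester 3-methoxy-2-methyl-2-(6-methyl-2-oxo-3-propanoyl-2H-pyran-4-yl)-3-oxopropanoic acid F3 (not isolated), which loses CO2 as a vinylogous β-keto acid and comes back to the route as 8.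

Step 5. The risk is slow attack on the hindered α-quaternary ester, so that opening of the pyranone by released methoxide or decay of the polyanion overtakes ring closure. The fallback sets out from 8 and reverses the order of ring closure and farnesylation. With no quaternary centre in the way, Cs2CO3 in DMF at 60 °C should close the same C6–C7 bond under thermodynamic control, with aromatisation, to 6,8-dihydroxy-3,5,7-trimethyl-1H-isochromen-1-one F4. Alkylative dearomatisation of its lithium phenolate with 9 (LiN(SiMe3)2, toluene, 0 °C), the reaction type used for C-prenylation of methylated orsellinates and acylphloroglucinols, should then give 11 together with its mirror image, (5R)-8-hydroxy-3,5,7-trimethyl-5-[(2E,6E)-3,7,11-trimethyldodeca-2,6,10-trien-1-yl]-1H-isochromene-1,6(5H)-dione F5. Alkylation at C7 or on oxygen is the regiochemical hazard of this fallback. Preparative chromatography on a chiral stationary phase delivers 11, where the fallback rejoins the route.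

**Further compounds**

F1 | step 4 | methyl (2R,4E,8E)-2,5,9,13-tetramethyl-2-(6-methyl-2-oxo-3-propanoyl-2H-pyran-4-yl)tetradeca-4,8,12-trienoate | CC(C)=CCC/C(C)=C/CC/C(C)=C/C[C@@](C)(C(=O)OC)c1c(C(=O)CC)c(=O)oc(C)c1
F2 | step 3 | 2,2,5-trimethyl-5-(6-methyl-2-oxo-3-propanoyl-2H-pyran-4-yl)-1,3-dioxane-4,6-dione | CCC(=O)c1c(C2(C)C(=O)OC(C)(C)OC2=O)cc(C)oc1=O
F3 | step 3 | 3-methoxy-2-methyl-2-(6-methyl-2-oxo-3-propanoyl-2H-pyran-4-yl)-3-oxopropanoic acid (racemic) | CCC(=O)c1c(C(C)(C(=O)O)C(=O)OC)cc(C)oc1=O
F4 | step 5 | 6,8-dihydroxy-3,5,7-trimethyl-1H-isochromen-1-one | Cc1cc2c(C)c(O)c(C)c(O)c2c(=O)o1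
F5 | step 5 | (5R)-8-hydroxy-3,5,7-trimethyl-5-[(2E,6E)-3,7,11-trimethyldodeca-2,6,10-trien-1-yl]-1H-isochromene-1,6(5H)-dione | CC(C)=CCC/C(C)=C/CC/C(C)=C/C[C@@]1(C)C(=O)C(C)=C(O)c2c1cc(C)oc2=O
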